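**Plan**

Ring numbering used throughout: C1 (CH bearing isopropenyl), C2, C3, C4(CH3)=C5, C6, C7=C8(CH3), C9(OH), C10, C11, C12(CH2OAc)=C13, C14(OAc), back to C1.
Cuts: the ring bond C1–C2 first; then C11–C12 (Negishi coupling); in the west half C6–C7 together with C8–CH3 (one three-component operation); in the east half C13–C14 (alkynylation).
Feature used: C1 is the γ-carbon of the 2-methylallyl unit C1–C(CH3)=CH2 (the isopropenyl group) and neighbours oxygenated C14. A C2 alkylcopper can therefore attack C1 of the allylic phosphate (EtO)2P(O)O–CH2–C(CH3)=C1H in SN2′ fashion, which closes the 14-membered ring, unveils the isopropenyl group and sets C1 in one event.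
Forward: west fragment C2–C11 (C2 latent as the CH2= end of a 1,3-diene, unmasked by 9-BBN), east fragment C12–C14 plus the allyl unit, union at C11–C12, phosphate, ring closure, desilylation. Helpers are the phosphate (lost in the ring closure) and silyl ethers.
Stereochemistry: C9 by Noyori transfer hydrogenation, C14 by zinc–ProPhenol alkynylation, C1 relayed from C14 in the ring closure; 4E bought, 7Z from anti-carbomagnesiation, 12E from trans-hydroalumination/iodination and a retentive coupling.

Key step: step 18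

Assumption: the (E)-enynol and the two silyl propargyl ethers used as starting materials are taken as commercial, and for each chiral catalyst the enantiomer named is the one expected to give the configuration drawn (its antipode would be used if the sense proved opposite).

**Route**

Step 1
Reactants: 1 bis(trimethylsilyl)acetylene; 2 3-chloropropanoyl chloride
Product: 3 5-chloro-1-(trimethylsilyl)pent-1-yn-3-one
Conditions: AlCl3, CH2Cl2, 0 °C
Reagents that add atoms: none
Why: Friedel–Crafts-type ipso-acylation of the alkynylsilane replaces one C–Si bond by the acyl group and is the standard entry to silyl ynones.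

Step 2
Reactants: 3 5-chloro-1-(trimethylsilyl)pent-1-yn-3-one
Product: 4 (S)-5-chloro-1-(trimethylsilyl)pent-1-yn-3-ol
Conditions: Ru(p-cymene)[(S,S)-TsDPEN] (1 mol %), i-PrOH, rt
Reagents that add atoms: none
Why: Noyori asymmetric transfer hydrogenation of an alkynyl ketone, in which the chiral Ru–H/N–H catalyst tells the alkynyl from the alkyl flank and should deliver hydride to the face giving the (S)-carbinol (future C9), the base-free complex avoiding loss of HCl from the β-chloro ketone.

Step 3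
Reactants: 4 (S)-5-chloro-1-(trimethylsilyl)pent-1-yn-3-ol
Product: 5 (S)-5-chloropent-1-yn-3-ol
Conditions: K2CO3 (cat.), MeOH, 0 °C
Reagents that add atoms: none
Why: Methoxide-induced protodesilylation of the alkynylsilane frees the terminal alkyne without touching the carbinol centre.

Step 4
Reactants: 6 (E)-3-methylpent-2-en-4-yn-1-ol
Product: 7 (E)-3-methylpenta-2,4-dien-1-ol
Conditions: H2 (1 atm), Pd/CaCO3 poisoned with Pb(OAc)2, quinoline, EtOAc, 0 °C to rt, stopped after 1 equiv H2
Reagents that add atoms: none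
Why: Lindlar semihydrogenation turns the terminal alkyne into the vinyl group and leaves the E trisubstituted alkene as bought.

Step 5
Reactants: 7 (E)-3-methylpenta-2,4-dien-1-ol
Product: 8 (E)-5-bromo-3-methylpenta-1,3-diene
Conditions: CBr4, PPh3, CH2Cl2, −20 to 0 °C, used at once
Reagents that add atoms: carbon tetrabromide, BrC(Br)(Br)Br
Why: Appel reaction, a neutral SN2 displacement at the primary allylic carbon that should keep the E geometry.

Step 6
Reactants: 5 (S)-5-chloropent-1-yn-3-ol; 8 (E)-5-bromo-3-methylpenta-1,3-diene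
Product: 10 (3S,4Z,7E)-1-chloro-4,8-dimethyldeca-4,7,9-trien-3-ol, via alkenylmagnesium chelate 9 (not isolated)
Conditions: MeMgBr (2.5 equiv), CuI (10 mol %), THF, −10 °C to rt; then 8, −30 to 0 °C
Reagents that add atoms: methylmagnesium bromide, C[Mg]Br
Why: Copper-catalysed anti-carbomagnesiation of the propargylic magnesium alkoxide puts methyl on the carbinol-proximal carbon and magnesium cis to oxygen in a five-membered chelate, so that copper-catalysed allylic substitution at the primary carbon of 8, with retention at the alkenyl carbon, gives the 7Z alkene, keeps the E diene and leaves C9 untouched.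

Step 7
Reactants: 10 (3S,4Z,7E)-1-chloro-4,8-dimethyldeca-4,7,9-trien-3-ol
Product: 11 tert-butyl{[(3S,4Z,7E)-1-chloro-4,8-dimethyldeca-4,7,9-trien-3-yl]oxy}dimethylsilane
Conditions: TBSOTf, 2,6-lutidine, CH2Cl2, −78 °C
Reagents that add atoms: tert-butyldimethylsilyl triflate, CC(C)(C)[Si](C)(C)OS(=O)(=O)C(F)(F)F
Why: Silylation with the triflate protects the hindered secondary allylic alcohol under buffered conditions that spare the diene.

Step 8
Reactants: 11 tert-butyl{[(3S,4Z,7E)-1-chloro-4,8-dimethyldeca-4,7,9-trien-3-yl]oxy}dimethylsilane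
Product: 12 tert-butyl{[(3S,4Z,7E)-1-iodo-4,8-dimethyldeca-4,7,9-trien-3-yl]oxy}dimethylsilane
Conditions: NaI, acetone, reflux, dark
Reagents that add atoms: sodium iodide, [Na+].[I-]
Why: Finkelstein exchange at the unhindered primary chloride gives the iodide needed for zinc insertion.

Step 9
Reactants: 13 tert-butyldimethyl(prop-2-yn-1-yloxy)silane
Product: 15 (E)-4-[(tert-butyldimethylsilyl)oxy]-3-methylbut-2-en-1-ol, via alkenylalane 14 (not isolated)
Conditions: Me3Al, Cp2ZrCl2 (20 mol %), CH2Cl2, 0 °C to rt; then n-BuLi, THF, −78 °C; (CH2O)n, −78 °C to rt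
Reagents that add atoms: trimethylaluminium, C[Al](C)C; paraformaldehyde (as formaldehyde), C=O
Why: Negishi carboalumination (syn methylalumination, methyl to the internal carbon) followed by hydroxymethylation of the derived alanate with retention fixes the E geometry, with CH2OTBS trans to the new CH2OH.

Step 10
Reactants: 15 (E)-4-[(tert-butyldimethylsilyl)oxy]-3-methylbut-2-en-1-ol
Product: 16 (E)-4-[(tert-butyldimethylsilyl)oxy]-3-methylbut-2-enal
Conditions: MnO2, CH2Cl2, rt
Reagents that add atoms: none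
Why: MnO2 oxidises the allylic alcohol to the enal under neutral conditions that should not isomerise the alkene.

Step 11
Reactants: 16 (E)-4-[(tert-butyldimethylsilyl)oxy]-3-methylbut-2-enal; 17 triethyl(prop-2-yn-1-yloxy)silane
Product: 18 (4R,5E)-7-[(tert-butyldimethylsilyl)oxy]-6-methyl-1-[(triethylsilyl)oxy]hept-5-en-2-yn-4-ol
Conditions: Me2Zn, (S,S)-ProPhenol (20 mol %), Ph3P=O (40 mol %), toluene, 0 to 4 °C
Reagents that add atoms: none
Why: Zinc–ProPhenol catalysed asymmetric alkynylation of an enal, in which the alkynylzinc is delivered to the Si face of the aldehyde in 1,2-fashion to set the carbinol (future C14) as R.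

Step 12
Reactants: 18 (4R,5E)-7-[(tert-butyldimethylsilyl)oxy]-6-methyl-1-[(triethylsilyl)oxy]hept-5-en-2-yn-4-ol
Product: 20 (2Z,4R,5E)-7-[(tert-butyldimethylsilyl)oxy]-2-iodo-6-methyl-1-[(triethylsilyl)oxy]hepta-2,5-dien-4-ol, via alkenylalanate 19 (not isolated)
Conditions: NaAlH2(OCH2CH2OCH3)2, THF, 0 °C; EtOAc quench; I2, THF, −78 °C
Reagents that add atoms: iodine, [I][I]
Why: Hydroxyl-directed trans-hydroalumination of the propargylic alcohol places aluminium on the distal alkyne carbon, cis to the carbinol carbon in a cyclic alanate, and iodinolysis with retention gives the Z alkenyl iodide, the low temperature preventing loss of the silyloxy group to an allene.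

Step 13
Reactants: 20 (2Z,4R,5E)-7-[(tert-butyldimethylsilyl)oxy]-2-iodo-6-methyl-1-[(triethylsilyl)oxy]hepta-2,5-dien-4-ol
Product: 21 (2Z,4R,5E)-7-[(tert-butyldimethylsilyl)oxy]-2-iodo-6-methylhepta-2,5-diene-1,4-diol
Conditions: PPTS (cat.), MeOH/CH2Cl2, 0 °C
Reagents that add atoms: none
Why: Mild acid methanolysis cleaves a primary triethylsilyl ether far faster than a primary tert-butyldimethylsilyl ether and is too weak to ionise the doubly allylic alcohol at 0 °C.

Step 14
Reactants: 21 (2Z,4R,5E)-7-[(tert-butyldimethylsilyl)oxy]-2-iodo-6-methylhepta-2,5-diene-1,4-diol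
Product: 22 (2Z,4R,5E)-7-[(tert-butyldimethylsilyl)oxy]-2-iodo-6-methylhepta-2,5-diene-1,4-diyl diacetate
Conditions: Ac2O, pyridine, DMAP (cat.), CH2Cl2, 0 °C to rt
Reagents that add atoms: acetic anhydride, CC(=O)OC(C)=O
Why: Acylation installs both acetates of the target while the C9 oxygen is still in the other fragment, so no later differentiation is needed.

Step 15
Reactants: 12 tert-butyl{[(3S,4Z,7E)-1-iodo-4,8-dimethyldeca-4,7,9-trien-3-yl]oxy}dimethylsilane; 22 (2Z,4R,5E)-7-[(tert-butyldimethylsilyl)oxy]-2-iodo-6-methylhepta-2,5-diene-1,4-diyl diacetate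
Product: 24 (2E,4R,5E,9S,10Z,13E)-6-(acetoxymethyl)-1,9-bis[(tert-butyldimethylsilyl)oxy]-2,10,14-trimethylhexadeca-2,5,10,13,15-pentaen-4-yl acetate, via alkylzinc iodide 23 (not isolated)
Conditions: Zn dust (activated with BrCH2CH2Br, Me3SiCl), LiCl, THF, 25 to 40 °C; then 22, PdCl2(IPr)(3-chloropyridine) (3 mol %), THF/NMP, rt
Reagents that add atoms: none
Why: Zinc insertion into the primary C–I bond followed by Negishi coupling with the alkenyl iodide, which retains alkene geometry, joins C11 to C12 with C11 cis to C14, the alkylzinc iodide leaving acetates, silyl ethers and the diene untouched.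

Step 16
Reactants: 24 (2E,4R,5E,9S,10Z,13E)-6-(acetoxymethyl)-1,9-bis[(tert-butyldimethylsilyl)oxy]-2,10,14-trimethylhexadeca-2,5,10,13,15-pentaen-4-yl acetate
Product: 25 (2E,4R,5E,9S,10Z,13E)-6-(acetoxymethyl)-9-[(tert-butyldimethylsilyl)oxy]-1-hydroxy-2,10,14-trimethylhexadeca-2,5,10,13,15-pentaen-4-yl acetate
Conditions: HF·pyridine, pyridine, THF, 0 °C
Reagents that add atoms: none
Why: Buffered HF·pyridine cleaves the unhindered primary allylic silyl ether much faster than the hindered secondary one at C9 and does not touch the acetates.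

Step 17
Reactants: 25 (2E,4R,5E,9S,10Z,13E)-6-(acetoxymethyl)-9-[(tert-butyldimethylsilyl)oxy]-1-hydroxy-2,10,14-trimethylhexadeca-2,5,10,13,15-pentaen-4-yl acetate
Product: 26 (2E,4R,5E,9S,10Z,13E)-6-(acetoxymethyl)-9-[(tert-butyldimethylsilyl)oxy]-1-[(diethoxyphosphoryl)oxy]-2,10,14-trimethylhexadeca-2,5,10,13,15-pentaen-4-yl acetate
Conditions: (EtO)2P(O)Cl, pyridine, DMAP (cat.), CH2Cl2, 0 °C
Reagents that add atoms: diethyl chlorophosphate, CCOP(=O)(Cl)OCC
Why: Phosphorylation of the only free hydroxyl makes the primary allylic position the one good leaving group of the molecule.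

Step 18
Reactants: 26 (2E,4R,5E,9S,10Z,13E)-6-(acetoxymethyl)-9-[(tert-butyldimethylsilyl)oxy]-1-[(diethoxyphosphoryl)oxy]-2,10,14-trimethylhexadeca-2,5,10,13,15-pentaen-4-yl acetate
Product: 28 (1R,4E,7Z,9S,12E,14S)-12-(acetoxymethyl)-9-[(tert-butyldimethylsilyl)oxy]-4,8-dimethyl-1-(prop-1-en-2-yl)cyclotetradeca-4,7,12-trien-14-yl acetate, via alkylborane 27 (not isolated)
Conditions: 9-BBN dimer (0.55 equiv), THF, 0 °C to rt; KOMe (1.0 equiv), 0 °C; then slow addition to CuOAc (20 mol %), THF, 60 °C, about 1 mM final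
Reagents that add atoms: none
Why: Proposed new method: anti-Markovnikov hydroboration of the only monosubstituted alkene (the C2=C3 vinyl end of the diene) gives the primary alkylborane 27, whose methoxyborate transfers the alkyl group to copper, and the tethered alkylcopper attacks C1, the γ-carbon of the primary allylic phosphate, with loss of phosphate and shift of the double bond into the isopropenyl group. The closest known reaction type is the intermolecular copper-catalysed γ-selective (SN2′) allyl–alkyl coupling of alkyl-9-BBN reagents with primary allylic phosphates, which has not been used to close a large ring. The 14-membered carbocycle closes in a 14-exo-trig mode, the C1=C(CH3) bond lying outside the new ring. The new C1 stereocentre is controlled by the adjacent C14 acetoxy carbon: allylic 1,3-strain with the cis methyl group holds the C14–H in the alkene plane, and copper should add to the face anti to the C14–O bond (Felkin–Anh-type 1,2-induction, as in SN2′ additions of zinc–copper reagents to 4-alkoxy allylic electrophiles), which gives the 1R,14S relation with the C13 tether gauche to the new bond. The step needs γ over α attack (α would give a 16-membered ring), chemoselective hydroboration and ring closure over oligomerisation; these are secured by the γ-preference of this copper system together with phosphate being a far better leaving group than the two acetates, by all other alkenes being trisubstituted, and by slow addition at high dilution.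

Step 19
Reactants: 28 (1R,4E,7Z,9S,12E,14S)-12-(acetoxymethyl)-9-[(tert-butyldimethylsilyl)oxy]-4,8-dimethyl-1-(prop-1-en-2-yl)cyclotetradeca-4,7,12-trien-14-yl acetate
Product: 29 (1R,4E,7Z,9S,12E,14S)-12-(acetoxymethyl)-9-hydroxy-4,8-dimethyl-1-(prop-1-en-2-yl)cyclotetradeca-4,7,12-trien-14-yl acetate (CNP0097266.2)
Conditions: HF·pyridine, THF, 0 °C to rt
Reagents that add atoms: none
Why: Fluoride cleavage of the last silyl ether under mildly acidic conditions should leave both allylic acetates in place and give no acyl migration to the distant C9 hydroxyl.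

**Compound list**

1 | bis(trimethylsilyl)acetylene | C[Si](C)(C)C#C[Si](C)(C)C | starting material
2 | 3-chloropropanoyl chloride | ClCCC(Cl)=O | starting material
3 | 5-chloro-1-(trimethylsilyl)pent-1-yn-3-one | C[Si](C)(C)C#CC(=O)CCCl | intermediate
4 | (S)-5-chloro-1-(trimethylsilyl)pent-1-yn-3-ol | C[Si](C)(C)C#C[C@@H](O)CCCl | intermediate
5 | (S)-5-chloropent-1-yn-3-ol | C#C[C@@H](O)CCCl | intermediate
6 | (E)-3-methylpent-2-en-4-yn-1-ol | C#C/C(C)=C/CO | starting material
7 | (E)-3-methylpenta-2,4-dien-1-ol | C=C/C(C)=C/CO | intermediate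
8 | (E)-5-bromo-3-methylpenta-1,3-diene | C=C/C(C)=C/CBr | intermediate
9 | cyclic (Z)-alkenylmagnesium alkoxide from 5 (5-(2-chloroethyl)-4-methyl-2,5-dihydro-1,2-oxamagnesole) | ClCC[C@@H]1O[Mg]C=C1C | intermediate
10 | (3S,4Z,7E)-1-chloro-4,8-dimethyldeca-4,7,9-trien-3-ol | C=C/C(C)=C/C/C=C(/C)[C@@H](O)CCCl | intermediate
11 | tert-butyl{[(3S,4Z,7E)-1-chloro-4,8-dimethyldeca-4,7,9-trien-3-yl]oxy}dimethylsilane | C=C/C(C)=C/C/C=C(/C)[C@@H](O[Si](C)(C)C(C)(C)C)CCCl | intermediate
12 | tert-butyl{[(3S,4Z,7E)-1-iodo-4,8-dimethyldeca-4,7,9-trien-3-yl]oxy}dimethylsilane | C=C/C(C)=C/C/C=C(/C)[C@@H](O[Si](C)(C)C(C)(C)C)CCI | intermediate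
13 | tert-butyldimethyl(prop-2-yn-1-yloxy)silane | C#CCO[Si](C)(C)C(C)(C)C | starting material
14 | (E)-alkenyldimethylalane from 13 | C[Al](C)/C=C(\C)CO[Si](C)(C)C(C)(C)C | intermediate
15 | (E)-4-[(tert-butyldimethylsilyl)oxy]-3-methylbut-2-en-1-ol | OC/C=C(\C)CO[Si](C)(C)C(C)(C)C | intermediate
16 | (E)-4-[(tert-butyldimethylsilyl)oxy]-3-methylbut-2-enal | O=C/C=C(\C)CO[Si](C)(C)C(C)(C)C | intermediate
17 | triethyl(prop-2-yn-1-yloxy)silane | C#CCO[Si](CC)(CC)CC | starting material
18 | (4R,5E)-7-[(tert-butyldimethylsilyl)oxy]-6-methyl-1-[(triethylsilyl)oxy]hept-5-en-2-yn-4-ol | CC[Si](CC)(CC)OCC#C[C@H](O)/C=C(\C)CO[Si](C)(C)C(C)(C)C | intermediate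
19 | cyclic sodium alkenylalanate from 18 (aluminium on C2, bound to the C4 oxygen) | CC[Si](CC)(CC)OCC1=C[C@@H](/C=C(\C)CO[Si](C)(C)C(C)(C)C)O[Al-]1(OCCOC)OCCOC.[Na+] | intermediate
20 | (2Z,4R,5E)-7-[(tert-butyldimethylsilyl)oxy]-2-iodo-6-methyl-1-[(triethylsilyl)oxy]hepta-2,5-dien-4-ol | CC[Si](CC)(CC)OC/C(I)=C/[C@H](O)/C=C(\C)CO[Si](C)(C)C(C)(C)C | intermediate
21 | (2Z,4R,5E)-7-[(tert-butyldimethylsilyl)oxy]-2-iodo-6-methylhepta-2,5-diene-1,4-diol | OC/C(I)=C/[C@H](O)/C=C(\C)CO[Si](C)(C)C(C)(C)C | intermediate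
22 | (2Z,4R,5E)-7-[(tert-butyldimethylsilyl)oxy]-2-iodo-6-methylhepta-2,5-diene-1,4-diyl diacetate | CC(=O)OC/C(I)=C/[C@H](OC(C)=O)/C=C(\C)CO[Si](C)(C)C(C)(C)C | intermediate
23 | [(3S,4Z,7E)-3-[(tert-butyldimethylsilyl)oxy]-4,8-dimethyldeca-4,7,9-trien-1-yl]zinc iodide | C=C/C(C)=C/C/C=C(/C)[C@@H](O[Si](C)(C)C(C)(C)C)CC[Zn]I | intermediate
24 | (2E,4R,5E,9S,10Z,13E)-6-(acetoxymethyl)-1,9-bis[(tert-butyldimethylsilyl)oxy]-2,10,14-trimethylhexadeca-2,5,10,13,15-pentaen-4-yl acetate | C=C/C(C)=C/C/C=C(/C)[C@@H](O[Si](C)(C)C(C)(C)C)CC/C(COC(C)=O)=C\[C@H](OC(C)=O)/C=C(\C)CO[Si](C)(C)C(C)(C)C | intermediate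
25 | (2E,4R,5E,9S,10Z,13E)-6-(acetoxymethyl)-9-[(tert-butyldimethylsilyl)oxy]-1-hydroxy-2,10,14-trimethylhexadeca-2,5,10,13,15-pentaen-4-yl acetate | C=C/C(C)=C/C/C=C(/C)[C@@H](O[Si](C)(C)C(C)(C)C)CC/C(COC(C)=O)=C\[C@H](OC(C)=O)/C=C(\C)CO | intermediate
26 | (2E,4R,5E,9S,10Z,13E)-6-(acetoxymethyl)-9-[(tert-butyldimethylsilyl)oxy]-1-[(diethoxyphosphoryl)oxy]-2,10,14-trimethylhexadeca-2,5,10,13,15-pentaen-4-yl acetate | C=C/C(C)=C/C/C=C(/C)[C@@H](O[Si](C)(C)C(C)(C)C)CC/C(COC(C)=O)=C\[C@H](OC(C)=O)/C=C(\C)COP(=O)(OCC)OCC | intermediate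
27 | 16-(9-borabicyclo[3.3.1]nonan-9-yl) adduct of 26 (boron on C2 of the ring numbering, C2=C3 saturated) | C1CC2CCCC(C1)B2CC/C(C)=C/C/C=C(/C)[C@@H](O[Si](C)(C)C(C)(C)C)CC/C(COC(C)=O)=C\[C@H](OC(C)=O)/C=C(\C)COP(=O)(OCC)OCC | intermediate
28 | (1R,4E,7Z,9S,12E,14S)-12-(acetoxymethyl)-9-[(tert-butyldimethylsilyl)oxy]-4,8-dimethyl-1-(prop-1-en-2-yl)cyclotetradeca-4,7,12-trien-14-yl acetate (ring numbering of the plan) | C=C(C)[C@H]1CC/C(C)=C/C/C=C(/C)[C@@H](O[Si](C)(C)C(C)(C)C)CC/C(COC(C)=O)=C\[C@@H]1OC(C)=O | intermediate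
29 | (1R,4E,7Z,9S,12E,14S)-12-(acetoxymethyl)-9-hydroxy-4,8-dimethyl-1-(prop-1-en-2-yl)cyclotetradeca-4,7,12-trien-14-yl acetate, CNP0097266.2 (ring numbering of the plan) | C=C(C)[C@H]1CC/C(C)=C/C/C=C(/C)[C@@H](O)CC/C(COC(C)=O)=C\[C@@H]1OC(C)=O | target

**Step count**

Total steps: 19. Longest linear sequence: 11 steps (steps 1, 2, 3, 6, 7, 8, 15 to 19; the east branch, steps 9 to 14 then 15 to 19, is equally long).

**Steps most likely to fail**

Step 18 (ring closure). The transfer of the alkyl group from boron to copper is bimolecular and slows at the dilution that ring closure needs, so oligomerisation or protodeboronation may outrun cyclisation. Attack at the CH2 end of the allyl unit would give the 16-membered ring, ring strain may override the facial preference at C1, and free methoxide may cleave an acetate. The fallback swaps the roles of the two C–C couplings, so that the copper coupling runs in its established intermolecular form and palladium closes the ring. It sets out from 11 and 22. Compound 22 is desilylated (HF·pyridine, pyridine) to (2Z,4R,5E)-7-hydroxy-2-iodo-6-methylhepta-2,5-diene-1,4-diyl diacetate F1 and phosphorylated to the diethyl phosphate F2. Compound 11 is hydroborated with 9-BBN at its vinyl end to the alkylborane F3, which is coupled with F2 (CuOAc, KOMe, THF, 60 °C) at C1 to give the open-chain chloro alkenyl iodide F4, with the isopropenyl group and the C1 centre set under the same control by C14. Finkelstein exchange gives the iodide F5, zinc insertion (Zn, LiCl; the alkenyl iodide is inert) gives the alkylzinc iodide F6, and an intramolecular Negishi coupling with the alkenyl iodide at high dilution closes the ring at C11–C12 and comes back to the route at 28.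

Step 6 (three-component assembly). The alkenylmagnesium/copper species may attack the dienyl bromide at C2 or C4 instead of C6 (allylic transposition along the diene), and the dienyl bromide may lose its E geometry by reversible ionisation before it is consumed. The fallback replaces the dienyl electrophile by a simple allylic bromide and makes the diene afterwards by elimination. It sets out from 5 (through 9). Commercial 3-butyn-1-ol is carboaluminated and hydroxymethylated (Me3Al, Cp2ZrCl2; n-BuLi; (CH2O)n) to (E)-3-methylpent-2-ene-1,5-diol F7 and converted (CBr4, PPh3) into (E)-1,5-dibromo-3-methylpent-2-ene F8. The chelate 9 is allylated at the allylic bromide of F8 to (3S,4Z,7E)-10-bromo-1-chloro-4,8-dimethyldeca-4,7-dien-3-ol F9, which is silylated to its tert-butyldimethylsilyl ether F10. DBU then removes HBr from the homoallylic bromide (its β-hydrogens are allylic; the primary chloride is far slower) and the route is rejoined at 11.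

Step 15 (fragment union). Zerovalent palladium may ionise the allylic acetates of 22 (π-allyl formation, allylic alkylation by the zinc reagent, 1,3-acetate shift) in competition with insertion into the C–I bond. The fallback makes the union before the acetates exist. It sets out from 20, which is silylated (TESOTf, 2,6-lutidine) to (2Z,4R,5E)-7-[(tert-butyldimethylsilyl)oxy]-2-iodo-6-methyl-1,4-bis[(triethylsilyl)oxy]hepta-2,5-diene F11 and coupled with 23 under the conditions of step 15 to the tetrasilyl ether F12. Both triethylsilyl groups are removed (PPTS, MeOH, 0 °C to rt) to give the diol F13, and acetylation (Ac2O, pyridine, DMAP) rejoins the route at 24.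

Further compounds
F1 | step 18 | (2Z,4R,5E)-7-hydroxy-2-iodo-6-methylhepta-2,5-diene-1,4-diyl diacetate | CC(=O)OC/C(I)=C/[C@H](OC(C)=O)/C=C(\C)CO
F2 | step 18 | (2Z,4R,5E)-7-[(diethoxyphosphoryl)oxy]-2-iodo-6-methylhepta-2,5-diene-1,4-diyl diacetate | CC(=O)OC/C(I)=C/[C@H](OC(C)=O)/C=C(\C)COP(=O)(OCC)OCC
F3 | step 18 | 9-[(3E,6Z,8S)-8-[(tert-butyldimethylsilyl)oxy]-10-chloro-3,7-dimethyldeca-3,6-dien-1-yl]-9-borabicyclo[3.3.1]nonane | C1CC2CCCC(C1)B2CC/C(C)=C/C/C=C(/C)[C@@H](O[Si](C)(C)C(C)(C)C)CCCl
F4 | step 18 | (2Z,4R,5R,8E,11Z,13S)-13-[(tert-butyldimethylsilyl)oxy]-15-chloro-2-iodo-8,12-dimethyl-5-(prop-1-en-2-yl)pentadeca-2,8,11-triene-1,4-diyl diacetate | C=C(C)[C@@H](CC/C(C)=C/C/C=C(/C)[C@@H](O[Si](C)(C)C(C)(C)C)CCCl)[C@@H](OC(C)=O)/C=C(I)/COC(C)=O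
F5 | step 18 | (2Z,4R,5R,8E,11Z,13S)-13-[(tert-butyldimethylsilyl)oxy]-2,15-diiodo-8,12-dimethyl-5-(prop-1-en-2-yl)pentadeca-2,8,11-triene-1,4-diyl diacetate | C=C(C)[C@@H](CC/C(C)=C/C/C=C(/C)[C@@H](O[Si](C)(C)C(C)(C)C)CCI)[C@@H](OC(C)=O)/C=C(I)/COC(C)=O
F6 | step 18 | alkylzinc iodide from F5 (zinc on C11 of the ring numbering) | C=C(C)[C@@H](CC/C(C)=C/C/C=C(/C)[C@@H](O[Si](C)(C)C(C)(C)C)CC[Zn]I)[C@@H](OC(C)=O)/C=C(I)/COC(C)=O
F7 | step 6 | (E)-3-methylpent-2-ene-1,5-diol | OCC/C(C)=C/CO
F8 | step 6 | (E)-1,5-dibromo-3-methylpent-2-ene | BrCC/C(C)=C/CBr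
F9 | step 6 | (3S,4Z,7E)-10-bromo-1-chloro-4,8-dimethyldeca-4,7-dien-3-ol | BrCC/C(C)=C/C/C=C(/C)[C@@H](O)CCCl
F10 | step 6 | {[(3S,4Z,7E)-10-bromo-1-chloro-4,8-dimethyldeca-4,7-dien-3-yl]oxy}(tert-butyl)dimethylsilane | BrCC/C(C)=C/C/C=C(/C)[C@@H](O[Si](C)(C)C(C)(C)C)CCCl
F11 | step 15 | (2Z,4R,5E)-7-[(tert-butyldimethylsilyl)oxy]-2-iodo-6-methyl-1,4-bis[(triethylsilyl)oxy]hepta-2,5-diene | CC[Si](CC)(CC)OC/C(I)=C/[C@H](O[Si](CC)(CC)CC)/C=C(\C)CO[Si](C)(C)C(C)(C)C
F12 | step 15 | (2E,4R,5E,9S,10Z,13E)-1,9-bis[(tert-butyldimethylsilyl)oxy]-2,10,14-trimethyl-4-[(triethylsilyl)oxy]-6-{[(triethylsilyl)oxy]methyl}hexadeca-2,5,10,13,15-pentaene | C=C/C(C)=C/C/C=C(/C)[C@@H](O[Si](C)(C)C(C)(C)C)CC/C(CO[Si](CC)(CC)CC)=C\[C@H](O[Si](CC)(CC)CC)/C=C(\C)CO[Si](C)(C)C(C)(C)C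
F13 | step 15 | (2E,4R,5E,9S,10Z,13E)-1,9-bis[(tert-butyldimethylsilyl)oxy]-6-(hydroxymethyl)-2,10,14-trimethylhexadeca-2,5,10,13,15-pentaen-4-ol | C=C/C(C)=C/C/C=C(/C)[C@@H](O[Si](C)(C)C(C)(C)C)CC/C(CO)=C\[C@H](O)/C=C(\C)CO[Si](C)(C)C(C)(C)C
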